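The constants used here stand for no real mixture; what happens was integrated by code.

Do not read a reagent excess as a finished reaction: in this scheme what counts is the free reagent, measured against one constant.

    reagent → decomposition product (k1 = 3.3 × 10⁻⁵ min⁻¹)
    target ⇌ isomer of the product B (K2 = 0.14, k2 = 0.014 min⁻¹)
    crystals ⇌ target, rate k3*(cs3 - [target]) while solid is left; crystals form when [target] > cs3 (cs3 = 9.0 mM, k3 = 12 min⁻¹)
    substrate + reagent ⇌ target (K4 = 70 M⁻¹, k4 = 4.7 M⁻¹ min⁻¹)
    substrate + reagent ⇌ isomer of the product A (K5 = 120 M⁻¹, k5 = 2.4 M⁻¹ min⁻¹)

substrate 0.020 M; reagent 0.0240 M; time 12 h

- conversion of substrate at 12 h
- amount of target at 12 h, in percent of the substrate charged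
- amount of isomer of the product A at 12 h, in percent of the substrate charged
- amount of target if the flask were left three thousand times as long, in percent of the substrate charged

Take the main flask and a neighbour, here called the dilute flask, which has the same reagent charge but a quarter of the substrate. Reckon both as equilibria, because the forward half-life of substrate towards isomer of the product A, 0.20 h, is short against 12 h, while the half-life of reagent decomposition, 15 d, is long against it.

Add up the bound forms: target, isomer of the product B per target, and isomer of the product A. Define Kd, the overall dissociation constant, as the reciprocal of their summed constants: 5.01 mM. Bound over free substrate is then b/Kd, with b the free reagent, so its logarithm counts the powers of ten by which b stands above Kd. With x bound, solve (substrate charge − x)(reagent charge − x) = Kd·x.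

In the main flask x is 13.5 mM, so b is 10.5 mM, or 0.321 decades above Kd. This gives 67.7% conversion, 23.7% target and 40.6% isomer of the product A, setting decomposition aside. Target at 4.74 mM stands below 9.0 mM, so I reckon no crystals at this state. In the dilute flask, x is 4.00 mM, so b stands at 20.0 mM, 0.601 decades up, and I reckon its conversion at 80.0% because free reagent there stands higher than in the main flask.

Very late, count free substrate at its charge; free reagent is then 0.200 of the reagent present. Over 36000 h the decay of reagent spans 6.20 decades, so target falls to <0.001%.

The forecast gives 67.3%, 23.6%, 40.4% and <0.001%, holding that “the reagent decomposes irreversibly, draining every reversible product back to substrate”.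

The simulation gives 67.3%, 23.6%, 40.4% and 0%, with crystals at 0%. The forward half-life of substrate towards isomer of the product A, 0.20 h, stands far below the 15 d of reagent decomposition. By 2.40 h, 99.7% of the turnover to isomer of the product A up to 12 h is done.

Now take the neighbouring reagent-poor flask, where reagent at 0.0060 M is the limiting reagent. Kd gives x = 4.53 mM, so b lies 0.533 decades below Kd, with conversion 22.7% and target 7.94%. The reagent-poor flask computes to 22.5% conversion and 7.90% target.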